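**Retrosynthetic overview**
- The strategy rests on C3, a secondary carbinol carbon flanked only by the C1=C2 vinyl group and the conjugated C4≡C5–C6≡C7 diyne. Cutting C3–C4 gives acrolein and the terminal diyne of the C4–C17 epoxy diyne, joined by a catalytic enantioselective zinc alkynylation that sets 3S.
- The linoleate C–O bond at C3 is made last by Steglich esterification, so the skipped Z,Z-diene never meets an organometallic reagent.
- The C7–C8 bond comes from SN2 displacement of an epoxy triflate by a silyl-capped butadiynide, followed by desilylation to free the diyne terminus.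
- The only ring, the trans-oxirane C9–O–C10, is formed first by Sharpless epoxidation of (E)-dec-2-en-1-ol, which sets 9R and 10R. No other ring is formed.

Key step: step 5

Assumption: the (R,R)-ProPhenol–zinc catalyst is taken to deliver the alkynyl group to the Re face of the bound aldehyde, the face it selects in its alkynylation reactions, which corresponds to 3S here. The C3 configuration of the diynol is to be confirmed by Mosher ester analysis, and if the sense is the reverse the (S,S)-ligand is used with no other change.

**Route**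

Step 1
Reactants: 1 (E)-dec-2-en-1-ol
Product: 2 [(2R,3R)-3-heptyloxiran-2-yl]methanol
Conditions: Ti(OiPr)4 (5 mol%), D-(−)-diethyl tartrate (6 mol%), t-BuOOH (2 equiv, anhydrous), 4 Å molecular sieves, CH2Cl2, −20 °C; then 10% NaOH in brine
Reagents that add atoms: tert-butyl hydroperoxide, CC(C)(C)OO
Why: Sharpless asymmetric epoxidation, in which the titanium–tartrate complex binds the allylic alcohol and the peroxide and delivers oxygen to one alkene face; with D-(−)-diethyl tartrate an E-2-alken-1-ol should give the (2R,3R)-epoxy alcohol, which sets C9 and C10 of the target, and the trans ring follows from the E alkene.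

Step 2
Reactants: 2 [(2R,3R)-3-heptyloxiran-2-yl]methanol
Product: 3 [(2R,3R)-3-heptyloxiran-2-yl]methyl trifluoromethanesulfonate
Conditions: Tf2O (1.1 equiv), 2,6-lutidine (1.3 equiv), CH2Cl2, −78 °C, 30 min; cold aq NaHCO3 wash, used crude at once
Reagents that add atoms: triflic anhydride, O=S(=O)(OS(=O)(=O)C(F)(F)F)C(F)(F)F
Why: O-sulfonylation of the primary alcohol with a hindered, non-nucleophilic pyridine base at low temperature should give the primary triflate without touching the oxirane or either stereocentre.

Step 3
Reactants: 3 [(2R,3R)-3-heptyloxiran-2-yl]methyl trifluoromethanesulfonate; 4 1,4-bis(trimethylsilyl)buta-1,3-diyne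
Product: 6 trimethyl{5-[(2R,3R)-3-heptyloxiran-2-yl]penta-1,3-diyn-1-yl}silane, via lithium (trimethylsilyl)butadiynide 5 (not isolated)
Conditions: 4 (1.5 equiv), MeLi·LiBr (1.4 equiv), THF, 0 °C → rt, 3 h; then −78 °C, 3 in THF–DMPU, −78 → −40 °C; aq NH4Cl
Reagents that add atoms: none
Why: Mono-desilylation of 4 by MeLi gives diynide 5, whose SN2 attack on the primary triflate (acetylide alkylation, far faster at −78 °C than opening of an oxirane without Lewis acid) forms the C7–C8 bond and leaves both epoxide stereocentres untouched.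

Step 4
Reactants: 6 trimethyl{5-[(2R,3R)-3-heptyloxiran-2-yl]penta-1,3-diyn-1-yl}silane
Product: 7 (2R,3R)-2-heptyl-3-(penta-2,4-diyn-1-yl)oxirane
Conditions: K2CO3 (0.3 equiv), MeOH–THF (1:1), 0 °C, 30 min; pentane/pH 7 buffer; solution kept cold, exchanged into toluene, dried and used at once
Reagents that add atoms: none
Why: Base-catalysed methanolysis of the alkynyl C–Si bond (protiodesilylation) is fast for a diynyl silane, and the cold, weakly basic medium should leave the oxirane and the C8 methylene alone.

Step 5
Reactants: 7 (2R,3R)-2-heptyl-3-(penta-2,4-diyn-1-yl)oxirane; 8 acrolein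
Product: 10 (3S)-8-[(2R,3R)-3-heptyloxiran-2-yl]oct-1-ene-4,6-diyn-3-ol, via methylzinc diynide 9 (not isolated)
Conditions: (R,R)-ProPhenol [2,6-bis{[(R)-2-(hydroxydiphenylmethyl)pyrrolidin-1-yl]methyl}-4-methylphenol] (20 mol%), Ph3P=O (40 mol%), ZnMe2 (2 equiv), toluene, 0 °C → rt, 1 h; then 8 (2 equiv, freshly distilled) by syringe pump, 4 °C, 24–48 h; aq NH4Cl
Reagents that add atoms: none
Why: ZnMe2 deprotonates the three hydroxyl groups of the ligand to give a dinuclear zinc complex and zincates the terminal C–H of 7 with loss of methane to give 9; acrolein then binds through its carbonyl oxygen to one zinc and the diynyl group passes from the neighbouring zinc to the carbonyl carbon, forming the C3–C4 bond as a zinc alkoxide that NH4Cl protonates. The closest known reaction type is the ProPhenol–ZnMe2-catalysed enantioselective addition of terminal 1,3-diynes to aldehydes, α,β-unsaturated ones included. No ring is closed. The new C3 stereocentre is set by the catalyst alone: the (R,R)-ligand pocket should expose the Re face of the bound aldehyde, which gives 3S, and the C9 and C10 centres, six bonds away, should have no say. The step needs 1,2- over 1,4-addition, zincation only at the diyne terminus and survival of the oxirane; these are secured by carbonyl activation on zinc with alkynyl transfer inside the complex, by the much higher acidity of the conjugated sp C–H than of the C8 methylene, by the absence of enolisable hydrogens in acrolein and by the mild Lewis acidity of the zinc species, while slow addition of acrolein should hold back uncatalysed addition and polymerisation.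

Step 6
Reactants: 10 (3S)-8-[(2R,3R)-3-heptyloxiran-2-yl]oct-1-ene-4,6-diyn-3-ol; 11 linoleic acid
Product: 13 (3S)-8-[(2R,3R)-3-heptyloxiran-2-yl]oct-1-ene-4,6-diyn-3-yl (9Z,12Z)-octadeca-9,12-dienoate, via O-linoleoyl-N,N'-dicyclohexylisourea 12 (not isolated)
Conditions: 11 (1.2 equiv), DCC (1.3 equiv), DMAP (0.1 equiv), CH2Cl2, 0 °C → rt, argon, dark
Reagents that add atoms: none
Why: Steglich esterification, in which DCC turns the acid into O-acylisourea 12 and DMAP transfers the acyl group to the C3 hydroxyl; the C3–O bond is not broken, so 3S is retained, and the neutral conditions should spare the oxirane, the diyne and the Z,Z-diene.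

**Compound list**

1 | (E)-dec-2-en-1-ol | CCCCCCC/C=C/CO | starting material
2 | [(2R,3R)-3-heptyloxiran-2-yl]methanol | OC[C@H]1O[C@@H]1CCCCCCC | intermediate
3 | [(2R,3R)-3-heptyloxiran-2-yl]methyl trifluoromethanesulfonate | O=S(=O)(OC[C@H]1O[C@@H]1CCCCCCC)C(F)(F)F | intermediate
4 | 1,4-bis(trimethylsilyl)buta-1,3-diyne | C[Si](C)(C)C#CC#C[Si](C)(C)C | starting material
5 | lithium (trimethylsilyl)butadiynide | [Li]C#CC#C[Si](C)(C)C | intermediate (not isolated)
6 | trimethyl{5-[(2R,3R)-3-heptyloxiran-2-yl]penta-1,3-diyn-1-yl}silane | C[Si](C)(C)C#CC#CC[C@H]1O[C@@H]1CCCCCCC | intermediate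
7 | (2R,3R)-2-heptyl-3-(penta-2,4-diyn-1-yl)oxirane | C#CC#CC[C@H]1O[C@@H]1CCCCCCC | intermediate
8 | acrolein (prop-2-enal) | C=CC=O | starting material
9 | methyl{5-[(2R,3R)-3-heptyloxiran-2-yl]penta-1,3-diyn-1-yl}zinc (methylzinc diynide) | C[Zn]C#CC#CC[C@H]1O[C@@H]1CCCCCCC | intermediate (not isolated)
10 | (3S)-8-[(2R,3R)-3-heptyloxiran-2-yl]oct-1-ene-4,6-diyn-3-ol | C=C[C@H](O)C#CC#CC[C@H]1O[C@@H]1CCCCCCC | intermediate
11 | linoleic acid, (9Z,12Z)-octadeca-9,12-dienoic acid | CCCCC/C=C\C/C=C\CCCCCCCC(=O)O | starting material
12 | O-linoleoyl-N,N'-dicyclohexylisourea | CCCCC/C=C\C/C=C\CCCCCCCC(=O)OC(=NC1CCCCC1)NC1CCCCC1 | intermediate (not isolated)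
13 | (3S)-8-[(2R,3R)-3-heptyloxiran-2-yl]oct-1-ene-4,6-diyn-3-yl (9Z,12Z)-octadeca-9,12-dienoate | C=C[C@@H](C#CC#CC[C@H]1O[C@@H]1CCCCCCC)OC(=O)CCCCCCC/C=C\C/C=C\CCCCC | target

**Summary**

Total step count: 6. Longest linear sequence: 6 steps (1 → 2 → 3 → 6 → 7 → 10 → 13).

**Steps most likely to fail**

Step 5. The risks are poor enantioface selectivity with so small an enal, and acrolein polymerising or adding uncatalysed faster than the catalyst turns over. The fallback keeps the C3–C4 bond between 7 and 8 but drops the chiral catalyst. Diyne 7 is deprotonated with LiN(SiMe3)2 in THF at −78 °C to lithium 5-[(2R,3R)-3-heptyloxiran-2-yl]penta-1,3-diyn-1-ide F1, which adds to acrolein 8 to give 8-[(2R,3R)-3-heptyloxiran-2-yl]oct-1-ene-4,6-diyn-3-ol as a mixture of C3 epimers F2. Lipase-mediated acylation (Pseudomonas cepacia lipase, vinyl acetate, hexane, rt) is then expected, by the Kazlauskas rule with vinyl as the medium and the diynyl chain as the large substituent, to acylate the 3R epimer to (3R)-8-[(2R,3R)-3-heptyloxiran-2-yl]oct-1-ene-4,6-diyn-3-yl acetate F3. The unreacted 3S alcohol is 10, separated from F3 by chromatography, and the route is rejoined at 10.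

Step 3. The risk is that the silyl diynide is too weak a nucleophile, so that the triflate decomposes before it is displaced. The fallback sets out from 3 and builds the diyne in two stages. Displacement with commercial lithium (trimethylsilyl)acetylide, LiC≡CSiMe3 (THF–DMPU, −78 °C), a stronger nucleophile, should give trimethyl{3-[(2R,3R)-3-heptyloxiran-2-yl]prop-1-yn-1-yl}silane F4. K2CO3 in methanol at 0 °C then frees (2R,3R)-2-heptyl-3-(prop-2-yn-1-yl)oxirane F5. Cadiot–Chodkiewicz coupling of F5 with (bromoethynyl)triisopropylsilane (CuCl, NH2OH·HCl, n-BuNH2, water–CH2Cl2, 0 °C) should give triisopropyl{5-[(2R,3R)-3-heptyloxiran-2-yl]penta-1,3-diyn-1-yl}silane F6. Bu4NF in THF at 0 °C removes the silyl group to give 7, where the route is rejoined.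

Step 2. The risk is loss of the epoxy triflate by ionisation, ring opening or elimination during its preparation and handling. The fallback sets out from 1 and reverses the order of events so that no epoxy sulfonate is needed. Alcohol 1 is converted by the Appel reaction (CBr4, PPh3, CH2Cl2, 0 °C) into (E)-1-bromodec-2-ene F7. F7 is coupled at its primary carbon with diynide 5 (made from 4 as in step 3) with CuBr·SMe2 (10 mol%) in THF from −78 to 0 °C to give (E)-trimethyl(tetradec-6-ene-1,3-diyn-1-yl)silane F8. Shi epoxidation of the isolated E alkene of F8 (D-fructose-derived ketone catalyst, KHSO5 as its triple salt 2KHSO5·KHSO4·K2SO4, K2CO3, Bu4NHSO4, MeCN–dimethoxymethane–aqueous buffer, 0 °C) is expected to give the (R,R)-oxirane from a trans-disubstituted alkene, which is 6, where the route is rejoined. Any material that loses its silyl group in the basic buffer is 7 and is combined with the product of step 4.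

**Further compounds**

F1 | step 5 | lithium 5-[(2R,3R)-3-heptyloxiran-2-yl]penta-1,3-diyn-1-ide | [Li]C#CC#CC[C@H]1O[C@@H]1CCCCCCC
F2 | step 5 | 8-[(2R,3R)-3-heptyloxiran-2-yl]oct-1-ene-4,6-diyn-3-ol, mixture of C3 epimers | C=CC(O)C#CC#CC[C@H]1O[C@@H]1CCCCCCC
F3 | step 5 | (3R)-8-[(2R,3R)-3-heptyloxiran-2-yl]oct-1-ene-4,6-diyn-3-yl acetate | C=C[C@@H](OC(C)=O)C#CC#CC[C@H]1O[C@@H]1CCCCCCC
F4 | step 3 | trimethyl{3-[(2R,3R)-3-heptyloxiran-2-yl]prop-1-yn-1-yl}silane | C[Si](C)(C)C#CC[C@H]1O[C@@H]1CCCCCCC
F5 | step 3 | (2R,3R)-2-heptyl-3-(prop-2-yn-1-yl)oxirane | C#CC[C@H]1O[C@@H]1CCCCCCC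
F6 | step 3 | triisopropyl{5-[(2R,3R)-3-heptyloxiran-2-yl]penta-1,3-diyn-1-yl}silane | CC(C)[Si](C(C)C)(C(C)C)C#CC#CC[C@H]1O[C@@H]1CCCCCCC
F7 | step 2 | (E)-1-bromodec-2-ene | CCCCCCC/C=C/CBr
F8 | step 2 | (E)-trimethyl(tetradec-6-ene-1,3-diyn-1-yl)silane | C[Si](C)(C)C#CC#CC/C=C/CCCCCCC
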